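**Remark on the target:** mallotophenone has no stereocentre and is achiral (two identical aryl groups on one CH2), so there is no enantiomer to select and the SMILES needs no stereodescriptor.

## Structural features

Mallotophenone is a diarylmethane: two identical benzene rings joined through one sp3 CH2 carbon, with no other ring and no chain longer than an acetyl group. Each ring is hexasubstituted; numbered from the bridge carbon (used throughout the discussion), C1 carries the CH2, C2 an OH, C3 the acetyl group, C4 an OH, C5 a CH3 and C6 an OCH3 (primed locants on the second ring). A mirror plane through the CH2 carbon exchanges the two rings. The fragile parts are the electron-rich Ar–CH2–Ar unit (acid-catalysed retro-Friedel–Crafts scission and bridge scrambling, oxidation at the doubly benzylic carbon) and the free polyphenol (air oxidation under base). The real difficulty is regiochemical: six different positions on each ring, three phloroglucinol oxygens to be told apart (O2 and O4 free, O6 methylated), and a single one-carbon link to be made without chain growth. The key step exploits the fact that, once the bridge and the C5 methyl are in place on a fully O-methylated core, C3 and C3′ are the only two ring C–H positions of a C2v-symmetric molecule. Both acetyl C–C bonds can therefore be made in one two-directional operation with no regiochemical choice, and each new carbonyl then sits beside exactly O2/O4 (to be freed) and remote from O6 (to be kept). In one sentence, the route is a two-directional double C-acetylation of a preformed, symmetric, fully O-methylated diarylmethane; this does not describe the usual plan, which bridges two finished acetophenone monomers with formaldehyde in the last step.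

## Logic of the disconnections

**6 ⇒ 5.** In the forward sense four O–CH3 bonds of 5 are cut, at O2, O4, O2′ and O4′. The cut is placed here because these four oxygens are exactly those ortho to a ketone carbonyl, whereas O6/O6′, which must stay methylated, are para to it and have only carbon neighbours (C1 and C5). The differentiation of the three oxygens of each ring is thereby reduced to a chelation problem. The gain is that 5 carries six identical protecting groups, no acidic or oxidisable phenol, and is a neutral compound that is easy to purify. The demand on the forward step is that a chelating Lewis acid cleaves both ortho ethers on both rings, spares the two para ethers and does not break the C1–CH2 bonds.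

**5 ⇒ 3 (through 4), the key disconnection.** The bonds C3–C(=O) and C3′–C(=O) are cut together. The reason is that C3 and C3′ are the only unsubstituted ring carbons of 3, each activated by two ortho and one para methoxy group, so the position of acylation is dictated by the substitution pattern and the symmetry. The gain is large: both carbonyl groups disappear and what remains is a C2v-symmetric hexaether with only three kinds of ring substituent. The demand is that an acetyl donor reacts twice, at two hindered positions flanked by methoxy groups, faster than any acid-induced ipso attack at C1 that would scramble the bridge.

**3 ⇒ 1 (through 2).** Both C1–CH2 bonds are cut, leading to two molecules of 1 and a one-carbon electrophile at the aldehyde oxidation level. The reason is that the two ring C–H positions of 1 are equivalent by symmetry, so no regiochemical question arises, and 1 already carries the C5 methyl group and all three oxygens. The gain is a single commercial arene as the only carbon source of both rings. The demand is that the condensation stops at the 2:1 stage: since 3 still has one C–H per ring, 1 must be in excess and the one-carbon electrophile limiting.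

## Other disconnections considered

**Alternative 1:** Cut both C1–CH2 bonds of the finished target, giving two molecules of the free monomer 1-(2,6-dihydroxy-4-methoxy-3-methylphenyl)ethanone A1 and formaldehyde. The forward key step is the biomimetic methylene bridging of A1 at its single free ring carbon. This is the plan that comes to mind first, and its last step is sound. Its weakness lies earlier: A1 has to be made by selective mono-O-methylation of 1-(2,4,6-trihydroxy-3-methylphenyl)ethanone A2, which in turn needs a mono-C-methylation of an acylphloroglucinol. Both alkylations rely on small innate reactivity differences of a free polyphenol and are prone to over-alkylation. The chosen plan takes every regiochemical decision from symmetry or from chelation, needs no partial alkylation, and is not longer.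

**Alternative 2:** Cut only one C1–CH2 bond and take the bridge carbon from a ring methyl group. The symmetric dimethyl monomer 1-(2,6-dihydroxy-4-methoxy-3,5-dimethylphenyl)ethanone A3 would be oxidised at one C-methyl (Ag2O, DDQ or an anode) to the o-quinone methide 2-acetyl-3-hydroxy-5-methoxy-4-methyl-6-methylidenecyclohexa-2,4-dien-1-one A4. A4 would then be intercepted by A1 in a conjugate (Friedel–Crafts-type) addition. The idea is attractive because either methyl of A3 gives the same A4. It is not preferred because the oxidant cannot distinguish the methyl groups of A3 from the methyl of A1, or from the two methyls and the more easily oxidised doubly benzylic CH2 of the product. Over-oxidation and scrambled bridging are therefore built into the mechanism. Two different monomers would also have to be made for a symmetric target.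

**Alternative 3:** Cut one C1–CH2 bond of 5 as an sp3–sp2 cross-coupling. The forward key step is a Suzuki–Miyaura reaction of the benzylic bromide 1-[3-(bromomethyl)-2,4,6-trimethoxy-5-methylphenyl]ethanone A5 with the arylboronate 1-[2,4,6-trimethoxy-3-methyl-5-(4,4,5,5-tetramethyl-1,3,2-dioxaborolan-2-yl)phenyl]ethanone A6, giving 5. It is not preferred because it discards the symmetry: two differently functionalised hexasubstituted halves must be prepared separately. In addition, A6 is a 2,6-dialkoxyarylboronate of the kind that protodeboronates readily, and both partners are di-ortho-substituted at the reacting carbon, so transmetalation and reductive elimination would be slow. The step count would be at least twice that of the chosen plan.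

Key step: step 2

## Route

Step 1
Reactants: 1 2,4,6-trimethoxytoluene (1,3,5-trimethoxy-2-methylbenzene), two molecules per bridge, used in excess
Product: 3 bis(2,4,6-trimethoxy-3-methylphenyl)methane, via (2,4,6-trimethoxy-3-methylphenyl)methanol 2 (not isolated)
Conditions: (CH2O)n (0.25 equiv CH2O per 1), p-TsOH·H2O (5 mol %), AcOH, 40 °C; excess 1 recovered
Reagents that add atoms: paraformaldehyde (reacts as formaldehyde), C=O
Why: Acid-catalysed hydroxymethylation followed by Friedel–Crafts benzylation (the classical arene–formaldehyde condensation to a diarylmethane): 1 is hydroxymethylated to 2, which ionises to a trimethoxybenzyl cation and is captured by a second molecule of 1. The two ring C–H positions of 1 are equivalent, so only chain growth has to be controlled, and the excess of 1 should hold the reaction at the 2:1 stage.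

Step 2
Reactants: 3 bis(2,4,6-trimethoxy-3-methylphenyl)methane
Product: 5 bis(3-acetyl-2,4,6-trimethoxy-5-methylphenyl)methane, via monoacetyl diarylmethane 4 (not isolated)
Conditions: Ac2O (3 equiv), Sc(OTf)3 (10 mol %), MeNO2, 0 → 40 °C
Reagents that add atoms: acetic anhydride, CC(=O)OC(C)=O
Why: Friedel–Crafts acylation (metal-triflate-catalysed variant with an anhydride) run in two directions: Sc(III) activates Ac2O to an acetyl cation equivalent, which attacks C3–H of one ring of 3 to give a σ-complex stabilised by two ortho and one para methoxy group, and proton loss to acetate gives 4 and AcOH; the same sequence on the other ring gives 5. No ring is closed and no stereocentre is formed, so the selectivity needed is positional and chemoselective only. Positional selectivity is secured by the substrate: C3 and C3′ are the only ring C–H positions of 3, and the sp3 CH2 insulates the rings electronically, so the second ring should react as the first did and excess anhydride carries 4 on to 5. The chemoselectivity needed is substitution at C–H in preference to ipso attack at C1, which could expel a trimethoxybenzyl cation and scramble the bridge. This is favoured because only the C3 σ-complex can collapse irreversibly by proton loss, because the by-product is acetic acid and not a hydrogen halide–Lewis acid pair, and because each ring is deactivated inductively once it is acylated. The closest known reaction is the acetylation of 1,3,5-trimethoxybenzene and its C-alkyl homologues, which proceeds under catalytic Lewis acid conditions even at positions flanked by two methoxy groups. The two new carbonyl groups are the handles that single out O2/O4 on each ring in the last step.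

Step 3
Reactants: 5 bis(3-acetyl-2,4,6-trimethoxy-5-methylphenyl)methane
Product: 6 mallotophenone [bis(3-acetyl-2,4-dihydroxy-6-methoxy-5-methylphenyl)methane]
Conditions: BCl3 (1 M in CH2Cl2, 10 equiv), CH2Cl2, −78 °C → rt; then ice–H2O
Reagents that add atoms: none
Why: Chelation-controlled Lewis-acid ether cleavage (BCl3 demethylation ortho to an aryl ketone): boron bound to the carbonyl oxygen forms a six-membered chelate with an ortho methoxy oxygen and chloride removes the methyl group as MeCl; with excess reagent the carbonyl can turn to the second, sterically compressed ortho ether, and the O–B bonds are hydrolysed on work-up. The C6 methoxy group has only carbon neighbours (C1 and C5) and cannot enter a five- or six-membered boron chelate, so it should persist at or below room temperature.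

## Compound list

1 | 2,4,6-trimethoxytoluene (1,3,5-trimethoxy-2-methylbenzene) | COc1cc(OC)c(C)c(OC)c1 | starting material
2 | (2,4,6-trimethoxy-3-methylphenyl)methanol | COc1cc(OC)c(CO)c(OC)c1C | intermediate (not isolated)
3 | bis(2,4,6-trimethoxy-3-methylphenyl)methane | COc1cc(OC)c(Cc2c(OC)cc(OC)c(C)c2OC)c(OC)c1C | intermediate
4 | 1-[2,4,6-trimethoxy-3-methyl-5-(2,4,6-trimethoxy-3-methylbenzyl)phenyl]ethanone | COc1cc(OC)c(Cc2c(OC)c(C)c(OC)c(C(C)=O)c2OC)c(OC)c1C | intermediate (not isolated)
5 | bis(3-acetyl-2,4,6-trimethoxy-5-methylphenyl)methane | COc1c(C)c(OC)c(C(C)=O)c(OC)c1Cc1c(OC)c(C(C)=O)c(OC)c(C)c1OC | intermediate
6 | mallotophenone, bis(3-acetyl-2,4-dihydroxy-6-methoxy-5-methylphenyl)methane | COc1c(C)c(O)c(C(C)=O)c(O)c1Cc1c(O)c(C(C)=O)c(O)c(C)c1OC | target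

## Step count and risks

Total step count: 3. Longest linear sequence: 3 steps (1 → 3 → 5 → 6).

**Key step, step 2.** What is most likely to go wrong is acid-induced scrambling of the bridge: ipso attack at C1 by the acylating species or by a proton, loss of a trimethoxybenzyl cation and its re-addition elsewhere, in competition with a slow acylation of the hindered C3–H. A second failure mode is stalling after the first ring has reacted. The cause is that C1 is activated by the same three methoxy groups as C3, and the cation that would leave is strongly stabilised. The fallback sets out from 1 and returns at 5, and it reverses the order of the two C–C bond formations. 1 is acetylated first (Ac2O, Sc(OTf)3 cat., MeNO2) to 1-(2,4,6-trimethoxy-3-methylphenyl)ethanone F1, which has a single ring C–H and a deactivated ring. Two molecules of F1 are then joined with paraformaldehyde under stronger acid (H2SO4 in AcOH) to give 5. In this order no unacylated, electron-rich diarylmethane is exposed to an acylating medium, and chain growth is impossible.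

**Step 1.** What is most likely to go wrong is over-condensation: the benzylic cation derived from 2 alkylates the remaining C–H positions of 3, leading to linear or cyclic oligomers. The cause is that each ring of 3 is about as nucleophilic as 1, so only the excess of 1 stands against chain growth. The fallback sets out from 1 and returns at 3, and it builds the bridge from a nucleophilic aryl–metal species so that no electrophilic chain growth can occur. 1 is monobrominated (NBS, MeCN, 0 °C) to 2-bromo-1,3,5-trimethoxy-4-methylbenzene F2. Bromine–lithium exchange (n-BuLi, THF, −78 °C) and addition of ethyl formate (0.5 equiv) give bis(2,4,6-trimethoxy-3-methylphenyl)methanol F3. Ionic hydrogenation (Et3SiH, TFA, CH2Cl2, 0 °C) then removes the hydroxyl group through the strongly stabilised diarylmethyl cation and gives 3.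

**Step 3.** What is most likely to go wrong is incomplete cleavage of the second ortho ether on each ring, or, under forcing, loss of the twisted C6 ether or Lewis-acid scission of the bridge. The cause is that the carbonyl can chelate only one ortho oxygen at a time, so the second cleavage is slower than the first. The fallback sets out from 1 and returns at 6, and it cleaves the ethers before the bridge exists. The ketone F1 (made from 1 as in the first fallback) is treated with BCl3, or if necessary with AlCl3 in hot chlorobenzene, which a monomer without a bridge can tolerate. This gives 1-(2,6-dihydroxy-4-methoxy-3-methylphenyl)ethanone F4. Two molecules of F4 are then bridged at their single free ring carbon with aqueous formaldehyde under mild acid or base to give 6.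

## Further compounds

F1 | step 2 | 1-(2,4,6-trimethoxy-3-methylphenyl)ethanone | COc1cc(OC)c(C(C)=O)c(OC)c1C
F2 | step 1 | 2-bromo-1,3,5-trimethoxy-4-methylbenzene | COc1cc(OC)c(Br)c(OC)c1C
F3 | step 1 | bis(2,4,6-trimethoxy-3-methylphenyl)methanol | COc1cc(OC)c(C(O)c2c(OC)cc(OC)c(C)c2OC)c(OC)c1C
F4 | step 3 | 1-(2,6-dihydroxy-4-methoxy-3-methylphenyl)ethanone | COc1cc(O)c(C(C)=O)c(O)c1C
A1 | alternative 1 | 1-(2,6-dihydroxy-4-methoxy-3-methylphenyl)ethanone | COc1cc(O)c(C(C)=O)c(O)c1C
A2 | alternative 1 | 1-(2,4,6-trihydroxy-3-methylphenyl)ethanone | CC(=O)c1c(O)cc(O)c(C)c1O
A3 | alternative 2 | 1-(2,6-dihydroxy-4-methoxy-3,5-dimethylphenyl)ethanone | COc1c(C)c(O)c(C(C)=O)c(O)c1C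
A4 | alternative 2 | 2-acetyl-3-hydroxy-5-methoxy-4-methyl-6-methylidenecyclohexa-2,4-dien-1-one | C=C1C(=O)C(C(C)=O)=C(O)C(C)=C1OC
A5 | alternative 3 | 1-[3-(bromomethyl)-2,4,6-trimethoxy-5-methylphenyl]ethanone | COc1c(C)c(OC)c(C(C)=O)c(OC)c1CBr
A6 | alternative 3 | 1-[2,4,6-trimethoxy-3-methyl-5-(4,4,5,5-tetramethyl-1,3,2-dioxaborolan-2-yl)phenyl]ethanone | COc1c(C)c(OC)c(C(C)=O)c(OC)c1B1OC(C)(C)C(C)(C)O1
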